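Follow one Z as it takes up G, and count its chances at each fork.

| flask | Z | G | D | remark | time |
|---|---|---|---|---|---|
| zeta | 5 mM | 2.5 mM | 25 mM | run made earlier |  |
| epsilon | 5 mM | 10 mM | 25 mM | run made earlier |  |
| gamma | 10 mM | 5 mM | 25 mM | run made earlier |  |
| flask | 5.0 mM | 5.00 mM | 25.0 mM |  | 6.0 min |

| run | time / min | X / % | Z / % |
|---|---|---|---|
| zeta | 0.667 | 30.5 | 55.1 |
| zeta | 2.00 | 26.9 | 53.7 |
| zeta | 3.00 | 27.6 | 53.0 |
| zeta | 5.00 | 26.9 | 53.0 |
| zeta | 8.00 | 26.7 | 53.4 |
| epsilon | 0.500 | 45.3 | 4.0 |
| epsilon | 1.00 | 40.3 | 2.8 |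
| epsilon | 2.00 | 39.8 | 2.9 |
| epsilon | 4.00 | 40.0 | 2.3 |
| epsilon | 8.00 | 39.7 | 1.9 |
| gamma | 0.500 | 31.5 | 52.4 |
| gamma | 1.00 | 28.1 | 52.1 |
| gamma | 2.00 | 27.7 | 52.5 |
| gamma | 4.00 | 26.7 | 52.2 |
| gamma | 8.00 | 27.2 | 52.4 |

(readings scatter by 0.5 percentage points)

- steps that have been proposed: X + G <-> D + L; X <-> J; Z + G <-> D + X

* equivalents of G to Z, everything else as given, that leave most X at 6.0 min
* the amount of X then, in percent of the Z charged
* the amount of X with the amounts as given

The runs flatten early. In the zeta run X falls from 30.5% to 26.9% at 2.00 min and still reads 26.7% at 8.00 min. We therefore reckon the flask at 6.0 min as an end state, which is thermodynamic control.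

The last zeta reading shows 46.6% of Z gone against G of 50.0% of the charge. L then reads at most 3.40%, within the scatter, and we book the whole missing part as J. That reads J per X as 0.745. A Z with one G exchanged therefore stands as X with the fork share, X over X plus J, of 0.573.

Our first way is a plain count for the flask: one equivalent, one exchange each, so X is 57.3%. Our second way lets two X swap a G into Z and L. At an end state the swap ratio, Z times L over X squared, contains neither G nor D.

The epsilon plateau reads Z 2.37% and X 39.8%. The balance leaves L 28.1%, so the ratio is 0.0419. X over the fork share, plus Z, plus L, makes the whole charge, and for a given X and ratio, Z plus L is smallest when Z and L are equal. Our reckoned peak of X is then 46.4%. The two ways part, and the count is the one that cheats: it allows no L, and the balance reads L of 28.1% in epsilon.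

In epsilon the balance reads free G as 0.119 of free D, so L per X reads 5.95 times G over D. At the peak G over D is 0.0344, which in the flask asks for 1.21 equivalents. In the flask at one equivalent, the balance makes Z exceed L by the free G, and our X is 44.9%.

The forecast, made apart from this reckoning, gives 1.2 equiv, 46.7% and 45.3%, and takes the end as “effectively equilibrium”.

The flask gives 43.9% of X, and the best charge gives 45.5% at 1.22 equiv.

    X + G ⇌ D + L (K = 6.00, k = 37.0 L mol⁻¹ s⁻¹)
    X ⇌ J (K = 0.750, k = 0.0220 s⁻¹)
    Z + G ⇌ D + X (K = 120, k = 42.0 L mol⁻¹ s⁻¹)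

At that best charge Z and L stand at 10.2% and 10.2%. In the flask, 32.9% of J at 6.00 min gives, by the fork share, 44.1% of X. The neighbour with 20 mM of Z holds 10.5% of J, so the share gives 14.1% of X, and that neighbour holds 14.0%.

(The numbers in the tables are calculated from invented constants, and the scatter is random.)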